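## The problem

Monotesone A is a flavanone. Ring A is a phloroglucinol-type benzene with free hydroxyls at C5 and C7. It is fused through C4a and C8a to ring C, a dihydropyranone holding O1, the C4 carbonyl and the C3 methylene. Ring B, a catechol with a prenyl group on O4' and a free O3', sits on C2.

C2 is the only stereocentre and must be S. Nothing else in the molecule can direct it, so it has to come from a chiral catalyst or a chiral building block. C2 is benzylic, bonded to O1 and β to the ketone. An enolate at C3 can therefore expel the ring A phenoxide (retro-oxa-Michael opening) and reclose without facial bias, so the route must avoid base once C2 is set.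

Four phenolic oxygens must be told apart and only O4' is alkylated. In the flavanone O3' and O4' do not differ in acidity and O7 is the most acidic, so the distinction is best drawn in a ring B precursor where a para carbonyl group singles out O4'.

The aryl prenyl ether is the fragile group. It is cleaved by zerovalent palladium with nucleophiles, reduced over palladium and hydrogen, and ionised by strong acid. It must enter after those operations, and the last unmasking must be mild.

The enabling feature is that C4 is a lone carbonyl carbon between C4a of ring A and the two-carbon unit C3-C2 that carries ring B, while C8a bears the oxygen that closes onto C2. Ring C therefore divides into an ortho-iodophenol (C4a-I, C8a-OH), carbon monoxide (C4) and an arylacetylene (C3, C2, ring B). The flat flavone that results is a prochiral β-aryl enone that can take hydride at C2 from one face.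

## Retrosynthesis

**17 from 16.** The last cut removes three acetal C-O bonds: 17 comes from its 5,7,3'-tris(methoxymethyl) ether 16. Acetals are chosen over silyl or acyl groups because they survive amine, palladium, hydrogenolysis, carbonate base and hydride, and cannot migrate between the neighbouring catechol oxygens. The forward step must cleave three aryl acetals by acid methanolysis without ionising the prenyl ether or disturbing C2.

**16 from 14.** The C2-H bond, and with it the stereocentre, is cut next: 16 comes from flavone 14 by enantioselective conjugate reduction, through silyl enol ether 15. Closing ring C on a chalcone would create C2 under equilibrating basic conditions. Reduction of the flavone creates it in an irreversible hydride transfer two steps from the end. The forward step needs face-selective hydride delivery to C2 and capture of the enolate before it can open ring C.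

**14 from 12 and 13, and 12 from 11.** The O4'-prenyl bond is cut to phenol 12 and prenyl bromide 13, and 12 is traced to benzyl ether 11. The prenyl group is thereby introduced after the palladium step and after hydrogenolysis. Both operations are placed on the achiral flavone, where carbonate base and hydrogen can do no stereochemical harm.

**11 from 3, 7 and 8.** The key cut breaks C4-C4a, C3-C4 and O1-C2, dividing 11 into iodophenol 3, arylacetylene 7 and carbon monoxide 8. This gives the whole carbon skeleton from three simple pieces in one flask and puts C4 at the ketone oxidation level directly. The forward reaction passes through ynone 9 and enaminone 10. It needs CO insertion before alkyne transfer and 6-endo rather than 5-exo closure.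

**7 from 6, 5 and 4.** The alkyne carbon of 7 is cut back to aldehyde 6 (one-carbon homologation). Compound 6 comes from 5 by acetal protection, and 5 from 3,4-dihydroxybenzaldehyde 4 by benzylation of the more acidic 4-hydroxyl. This is where O4' is singled out.

**3 from 2 and 1.** The C-I bond of 3 is cut to give 2, and 2 comes from phloroglucinol 1 by double acetal protection. Protecting first makes 2 the only possible bis-ether. The one remaining selectivity question is iodination ortho rather than para to the free hydroxyl, where both statistics and sterics favour 3.

## Roads not taken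

**Alternative 1:** The cut runs through ring A. C8-C8a, C5-C6, C7-C8 and C4a-C5 are broken, leaving diazoketone A2 (a C2-aryl dihydropyranone with a diazoacetyl group on C8a) and silyloxyalkyne A3.
- **Forward step:** irradiation of A2 causes a Wolff rearrangement in which C8a migrates to the diazo carbon. The ketene adds A3 in a (2+2) sense, the cyclobutenone opens, and six-electron closure and tautomerisation give A1 with O5 free and O7 silylated.
- **Merits:** the stereocentre would be set early by an asymmetric hetero-Diels-Alder reaction, so no late enantioselective step is needed. No palladium or hydrogen is used, so the prenyl ether could be carried from the start. The ending is a fluoride desilylation, which is gentler on the prenyl ether than the acid step chosen here; in that respect this road is better.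
- **Weak points:** A2 is a diazoketone on a vinylogous ester and costs several steps. The photolysis must tolerate an enone chromophore and an aryl allyl ether. The thermal stages heat a ring whose C2-O1 bond can open, which would erode the early stereocentre. A3 must be made and used fresh.
- **Comparison:** against the gentler ending, the chosen plan sets convergence from two cheap aromatic building blocks, close precedent for every bond made in the key step, and a stereocentre created two steps from the end and never heated.

**Alternative 2:** The cut breaks C3-C4 and O1-C2, giving salicylaldehyde A5, styrene A6 and orthoformate A7.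
- **Forward step:** a chiral Brønsted acid turns A5 and A7 into a 4-methoxy ortho-quinone methide, which adds A6 in an inverse-demand hetero-Diels-Alder reaction. The product is the 2,4-cis flavan A4, with C2 and C4 set in the ring-forming event.
- **Merits:** ring closure and stereocentre come from one catalytic step and there is no flat intermediate to reduce. On that point it is more direct than annulation followed by reduction.
- **Weak points:** C4 arrives as a methyl ether and must be raised to the ketone. Cleaving a benzylic methyl ether on so electron-rich a flavan invites ionisation at C4, with elimination across C3-C4 and loss of silyl groups, before an oxidation can follow. The benzyl-for-prenyl exchange is still needed. A silyl ether on O3' beside a phenol to be freed on O4' can migrate. High induction is documented mainly for simpler partners.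
- **Comparison:** the chosen plan delivers C4 at the correct oxidation level from CO and uses acetals that cannot migrate. It pays for this with a separate enantioselective step.

**Alternative 3:** The cut breaks O1-C8a and C4-C4a, giving aryne precursor A9 and the enantiopure β-hydroxy ester A10.
- **Forward step:** fluoride releases the aryne from A9. The C2 alkoxide of A10 adds at C8a, the aryne carbon remote from the neighbouring alkoxy group, and the aryl anion at C4a attacks the ester. The product A8 is identical with 16.
- **Merits:** it is the shortest road. The stereocentre comes from a reliable asymmetric aldol or ketone reduction, the prenyl ether is present from the start, and the product is one step from the target. If it worked it would be shorter than the chosen plan.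
- **Weak points:** the alkoxide of a β-hydroxy ester in a basic fluoride medium can undergo retro-aldol cleavage or dehydration. The aryl anion can be protonated before it reaches the ester. The flavanone then sits in base, where ring opening and reclosure racemise C2. A9 needs about four steps from 2.
- **Comparison:** against the brevity, the chosen plan sets the absence of base after C2 exists and a ring-forming step with no configurational risk.

Key step: step 6

Assumptions:
- Flavonoid numbering is used (O1, C2, C3, C4, C4a, C5 to C8, C8a; ring B primed).
- The (S) antipode of DTBM-SEGPHOS is written in step 9. Which antipode leads to the S configuration is to be settled on a small scale, and the other antipode is used if the sense is opposite.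

## Route

Step 1
Reactants: 1 phloroglucinol
Product: 2 3,5-bis(methoxymethoxy)phenol
Conditions: MOMCl (2.0 equiv), i-Pr2NEt, THF/DMF, 0 °C to rt
Reagents that add atoms: chloromethyl methyl ether, COCCl
Why: Williamson-type O-alkylation of the phenoxide by an α-chloro ether; 2 is the only bis-ether the symmetric triol can give, so chromatography only has to remove the mono- and tris-ethers, and the mono-ether can be resubmitted.

Step 2
Reactants: 2 3,5-bis(methoxymethoxy)phenol
Product: 3 2-iodo-3,5-bis(methoxymethoxy)phenol
Conditions: N-iodosuccinimide (1.0 equiv), CH2Cl2, −20 °C to 0 °C, dark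
Reagents that add atoms: N-iodosuccinimide, O=C1CCC(=O)N1I
Why: Electrophilic aromatic iodination of an activated phenol under neutral conditions that spare the acetals; the two equivalent positions ortho to the free hydroxyl are favoured statistically and sterically over the position between the two acetal oxygens, and the symmetric 4-iodo isomer should be separable by chromatography.

Step 3
Reactants: 4 3,4-dihydroxybenzaldehyde
Product: 5 4-(benzyloxy)-3-hydroxybenzaldehyde
Conditions: BnBr (1.1 equiv), NaHCO3, NaI (cat.), DMF, 40 °C
Reagents that add atoms: benzyl bromide, BrCc1ccccc1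
Why: Regioselective Williamson etherification; the 4-hydroxyl, para to the formyl group, is the more acidic, so the weak base ionises and alkylates it alone.

Step 4
Reactants: 5 4-(benzyloxy)-3-hydroxybenzaldehyde
Product: 6 4-(benzyloxy)-3-(methoxymethoxy)benzaldehyde
Conditions: MOMCl, i-Pr2NEt, CH2Cl2, 0 °C to rt
Reagents that add atoms: chloromethyl methyl ether, COCCl
Why: Standard methoxymethyl protection of a phenol; the aldehyde and benzyl ether are inert.

Step 5
Reactants: 6 4-(benzyloxy)-3-(methoxymethoxy)benzaldehyde
Product: 7 1-(benzyloxy)-4-ethynyl-2-(methoxymethoxy)benzene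
Conditions: dimethyl (1-diazo-2-oxopropyl)phosphonate, K2CO3, MeOH, rt
Reagents that add atoms: dimethyl (1-diazo-2-oxopropyl)phosphonate, COP(=O)(OC)C(=[N+]=[N-])C(C)=O
Why: Seyferth-Gilbert homologation in the Ohira-Bestmann variant; methanolysis frees the diazomethylphosphonate anion, which olefinates the aldehyde, and loss of N2 with 1,2-hydrogen shift gives the terminal alkyne under conditions to which both ethers are stable.

Step 6
Reactants: 3 2-iodo-3,5-bis(methoxymethoxy)phenol; 7 1-(benzyloxy)-4-ethynyl-2-(methoxymethoxy)benzene; 8 carbon monoxide
Product: 11 2-[4-(benzyloxy)-3-(methoxymethoxy)phenyl]-5,7-bis(methoxymethoxy)-4H-chromen-4-one, via ynone 9 (not isolated), via enaminone 10 (not isolated)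
Conditions: PdCl2(PPh3)2 (5 mol%), CO (20 bar), Et2NH, 120 °C, autoclave
Reagents that add atoms: none
Why: The closest known reaction type is the palladium-catalysed carbonylative coupling-annulation of ortho-iodophenols with terminal arylacetylenes in a secondary amine, which gives flavones. PdCl2(PPh3)2 is reduced in the medium to zerovalent palladium, which inserts into the C-I bond of 3; CO insertion gives the aroylpalladium species (C4-C4a), and amine-assisted transfer of the acetylide of 7 with reductive elimination gives ynone 9 (C3-C4). Et2NH adds to the ynone at C2 to give enaminone 10, and the ortho-hydroxyl closes ring C by 6-endo-trig addition at C2 with loss of the amine (O1-C2), giving the aromatic pyranone of 11. No stereocentre is formed. CO insertion must precede alkyne transfer, since direct coupling would lead by 5-endo closure to a 2-arylbenzofuran; the CO pressure, the absence of a copper co-catalyst and the relief of strain on acylating a doubly ortho-substituted arylpalladium favour insertion. Alkyne transfer must also outrun attack of the amine on the acylpalladium, which ready deprotonation of the palladium-bound arylacetylene in the amine favours, the diethylamide being the by-product to watch. Closure must be 6-endo and not 5-exo to the aurone, and the enaminone route secures this because the amine has made C2 the electrophilic carbon and is the leaving group there. The acetals and the benzyl ether are inert to amine, CO and palladium.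

Step 7
Reactants: 11 2-[4-(benzyloxy)-3-(methoxymethoxy)phenyl]-5,7-bis(methoxymethoxy)-4H-chromen-4-one
Product: 12 2-[4-hydroxy-3-(methoxymethoxy)phenyl]-5,7-bis(methoxymethoxy)-4H-chromen-4-one
Conditions: H2 (1 bar), Pd/C (10 wt%), EtOAc/THF, rt
Reagents that add atoms: none
Why: Hydrogenolysis of a benzyl aryl ether; the C2-C3 double bond of the chromone is part of an aromatic pyranone and should resist reduction at 1 bar, and the acetals are stable in a neutral aprotic solvent.

Step 8
Reactants: 12 2-[4-hydroxy-3-(methoxymethoxy)phenyl]-5,7-bis(methoxymethoxy)-4H-chromen-4-one; 13 1-bromo-3-methylbut-2-ene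
Product: 14 5,7-bis(methoxymethoxy)-2-[3-(methoxymethoxy)-4-(3-methylbut-2-enyloxy)phenyl]-4H-chromen-4-one
Conditions: K2CO3, DMF, rt
Reagents that add atoms: none
Why: Williamson etherification; the 4'-hydroxyl of a flavone is a vinylogous acid fully ionised by carbonate and is O-alkylated by the primary allylic bromide at room temperature, and on the achiral flavone the base can harm no stereocentre.

Step 9
Reactants: 14 5,7-bis(methoxymethoxy)-2-[3-(methoxymethoxy)-4-(3-methylbut-2-enyloxy)phenyl]-4H-chromen-4-one
Product: 16 (S)-5,7-bis(methoxymethoxy)-2-[3-(methoxymethoxy)-4-(3-methylbut-2-enyloxy)phenyl]chroman-4-one, via silyl enol ether 15 (not isolated)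
Conditions: Cu(OAc)2·H2O (5 mol%), (S)-DTBM-SEGPHOS (5.5 mol%), (EtO)2MeSiH (3 equiv), toluene/THF, 0 °C to rt; then AcOH, THF/H2O, rt
Reagents that add atoms: none
Why: Asymmetric conjugate reduction with a bisphosphine-ligated copper hydride, a reaction type established for chromones and β-aryl enones; the hydride adds to C2 on the face selected by the chiral ligand, which sets C2 as S. The copper enolate is silylated to 15, which masks the ketone from 1,2-reduction and removes the enolate before it can expel the ring A phenoxide, and mildly acidic hydrolysis releases 16 without base. The unactivated prenyl alkene is not hydrocuprated.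

Step 10
Reactants: 16 (S)-5,7-bis(methoxymethoxy)-2-[3-(methoxymethoxy)-4-(3-methylbut-2-enyloxy)phenyl]chroman-4-one
Product: 17 monotesone A, (S)-5,7-dihydroxy-2-[3-hydroxy-4-(3-methylbut-2-enyloxy)phenyl]chroman-4-one
Conditions: HCl (1.25 M in MeOH), THF, 0 °C to rt
Reagents that add atoms: none
Why: Acid-catalysed acetal methanolysis, each methoxymethyl group leaving as dimethoxymethane; ionisation of an O,O-acetal to an oxocarbenium ion is much faster than ionisation of an aryl prenyl ether to an allyl cation, so dilute acid at or below room temperature should free the three phenols and keep the ether. The medium is never basic, so C2 is not epimerised.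

## Compound list

1 | phloroglucinol (benzene-1,3,5-triol) | Oc1cc(O)cc(O)c1 | starting material
2 | 3,5-bis(methoxymethoxy)phenol | COCOc1cc(O)cc(OCOC)c1 | intermediate
3 | 2-iodo-3,5-bis(methoxymethoxy)phenol | COCOc1cc(O)c(I)c(OCOC)c1 | intermediate
4 | 3,4-dihydroxybenzaldehyde | O=Cc1ccc(O)c(O)c1 | starting material
5 | 4-(benzyloxy)-3-hydroxybenzaldehyde | O=Cc1ccc(OCc2ccccc2)c(O)c1 | intermediate
6 | 4-(benzyloxy)-3-(methoxymethoxy)benzaldehyde | O=Cc1ccc(OCc2ccccc2)c(OCOC)c1 | intermediate
7 | 1-(benzyloxy)-4-ethynyl-2-(methoxymethoxy)benzene | C#Cc1ccc(OCc2ccccc2)c(OCOC)c1 | intermediate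
8 | carbon monoxide | [C-]#[O+] | starting material
9 | 3-[4-(benzyloxy)-3-(methoxymethoxy)phenyl]-1-[2-hydroxy-4,6-bis(methoxymethoxy)phenyl]prop-2-yn-1-one (ynone) | O=C(C#Cc1ccc(OCc2ccccc2)c(OCOC)c1)c1c(O)cc(OCOC)cc1OCOC | intermediate (not isolated)
10 | (E)-3-[4-(benzyloxy)-3-(methoxymethoxy)phenyl]-3-(diethylamino)-1-[2-hydroxy-4,6-bis(methoxymethoxy)phenyl]prop-2-en-1-one (enaminone; drawn E, the geometry is lost on ring closure) | CCN(CC)/C(=C/C(=O)c1c(O)cc(OCOC)cc1OCOC)c1ccc(OCc2ccccc2)c(OCOC)c1 | intermediate (not isolated)
11 | 2-[4-(benzyloxy)-3-(methoxymethoxy)phenyl]-5,7-bis(methoxymethoxy)-4H-chromen-4-one | O=c1cc(-c2ccc(OCc3ccccc3)c(OCOC)c2)oc2cc(OCOC)cc(OCOC)c12 | intermediate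
12 | 2-[4-hydroxy-3-(methoxymethoxy)phenyl]-5,7-bis(methoxymethoxy)-4H-chromen-4-one | O=c1cc(-c2ccc(O)c(OCOC)c2)oc2cc(OCOC)cc(OCOC)c12 | intermediate
13 | 1-bromo-3-methylbut-2-ene (prenyl bromide) | CC(C)=CCBr | starting material
14 | 5,7-bis(methoxymethoxy)-2-[3-(methoxymethoxy)-4-(3-methylbut-2-enyloxy)phenyl]-4H-chromen-4-one | CC(C)=CCOc1ccc(-c2cc(=O)c3c(OCOC)cc(OCOC)cc3o2)cc1OCOC | intermediate
15 | (S)-4-[diethoxy(methyl)silyloxy]-5,7-bis(methoxymethoxy)-2-[3-(methoxymethoxy)-4-(3-methylbut-2-enyloxy)phenyl]-2H-chromene (silyl enol ether) | CC(C)=CCOc1ccc([C@@H]2C=C(O[Si](C)(OCC)OCC)c3c(OCOC)cc(OCOC)cc3O2)cc1OCOC | intermediate (not isolated)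
16 | (S)-5,7-bis(methoxymethoxy)-2-[3-(methoxymethoxy)-4-(3-methylbut-2-enyloxy)phenyl]chroman-4-one | CC(C)=CCOc1ccc([C@@H]2CC(=O)c3c(OCOC)cc(OCOC)cc3O2)cc1OCOC | intermediate
17 | monotesone A, (S)-5,7-dihydroxy-2-[3-hydroxy-4-(3-methylbut-2-enyloxy)phenyl]chroman-4-one | CC(C)=CCOc1ccc([C@@H]2CC(=O)c3c(O)cc(O)cc3O2)cc1O | target

## Step count and risks

Total: 10 steps. Longest linear sequence: 8 steps (steps 3, 4, 5, 6, 7, 8, 9 and 10 from 4); the ring A branch (steps 1 and 2) joins at step 6.

**Step 6 (key step).**
- **What may go wrong:** oxidative addition of zerovalent palladium into the electron-rich, doubly ortho-substituted C-I bond may be slow. That gives time for capture of the acylpalladium by the amine (amide formation), for coupling without CO uptake followed by 5-endo closure, or for 5-exo closure of the ynone.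
- **Fallback:** separate the carbon-carbon bond formation from the ring closure. Starting from 3, acetylation (Ac2O, pyridine) gives 2-iodo-3,5-bis(methoxymethoxy)phenyl acetate F1, a less electron-rich iodide. Carbonylative Sonogashira coupling of F1 with 7 and 8 under a tertiary amine (PdCl2(PPh3)2, CuI, Et3N, THF, CO 1 bar, rt) gives the isolable O-acetyl ynone F2, which a tertiary amine cannot add to. Treating F2 with Et2NH in EtOH removes the acetate by aminolysis, forms the enaminone and closes ring C, returning to the route at 11.

**Step 9.**
- **What may go wrong:** hydrocupration of the electron-rich chromone may be slow. The copper enolate may expel the ring A phenoxide before silyl transfer, leading to ring opening and further reduction. Facial selectivity may be insufficient.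
- **Fallback:** reduce without selectivity and resolve. Starting from 14, 1,4-reduction with LiBH(s-Bu)3 (THF, −78 °C) gives the racemic flavanone F3. Kinetic resolution by asymmetric transfer hydrogenation (RuCl(p-cymene)[TsDPEN], HCO2H/Et3N), using the catalyst antipode that consumes the (2R)-ketone, converts that enantiomer into the cis-(2R,4R)-flavan-4-ol F4. The unreacted (S)-ketone is 16, where the route is rejoined, at the cost of at most half of the material.

**Step 10.**
- **What may go wrong:** the prenyl ether may be lost by acid ionisation, or methanol or HCl may add to the trisubstituted alkene, before the slower acetals on O7 and O3' are cleaved.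
- **Fallback:** a non-protic trans-protection. Starting from 16, TMSOTf with 2,2'-bipyridyl (MeCN, 0 °C) converts the aryl acetals into silyl ethers, the bipyridyl taking up the methoxymethyl carbon. This gives the tris(trimethylsilyl) ether of monotesone A F5, which neutral aqueous methanol hydrolyses to 17.

**Step 2.**
- **What may go wrong:** iodination may occur para to the free hydroxyl, between the two acetal oxygens, or a second iodine may be introduced.
- **Fallback:** directed ortho-metalation. Starting from 2, carbamoylation (ClCONEt2, K2CO3, MeCN) gives 3,5-bis(methoxymethoxy)phenyl diethylcarbamate F6. Lithiation with s-BuLi/TMEDA (THF, −78 °C) between the carbamate, the strongest director, and the neighbouring acetal oxygen, followed by I2, gives 2-iodo-3,5-bis(methoxymethoxy)phenyl diethylcarbamate F7. Cleavage of the carbamate (KOH, EtOH, reflux) returns to the route at 3.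

## Further compounds

F1 | step 6 | 2-iodo-3,5-bis(methoxymethoxy)phenyl acetate | CC(=O)Oc1cc(OCOC)cc(OCOC)c1I
F2 | step 6 | 2-{3-[4-(benzyloxy)-3-(methoxymethoxy)phenyl]prop-2-ynoyl}-3,5-bis(methoxymethoxy)phenyl acetate | CC(=O)Oc1cc(OCOC)cc(OCOC)c1C(=O)C#Cc1ccc(OCc2ccccc2)c(OCOC)c1
F3 | step 9 | racemic 5,7-bis(methoxymethoxy)-2-[3-(methoxymethoxy)-4-(3-methylbut-2-enyloxy)phenyl]chroman-4-one | CC(C)=CCOc1ccc(C2CC(=O)c3c(OCOC)cc(OCOC)cc3O2)cc1OCOC
F4 | step 9 | (2R,4R)-5,7-bis(methoxymethoxy)-2-[3-(methoxymethoxy)-4-(3-methylbut-2-enyloxy)phenyl]chroman-4-ol | CC(C)=CCOc1ccc([C@H]2C[C@@H](O)c3c(OCOC)cc(OCOC)cc3O2)cc1OCOC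
F5 | step 10 | (S)-2-[4-(3-methylbut-2-enyloxy)-3-(trimethylsilyloxy)phenyl]-5,7-bis(trimethylsilyloxy)chroman-4-one | CC(C)=CCOc1ccc([C@@H]2CC(=O)c3c(O[Si](C)(C)C)cc(O[Si](C)(C)C)cc3O2)cc1O[Si](C)(C)C
F6 | step 2 | 3,5-bis(methoxymethoxy)phenyl diethylcarbamate | CCN(CC)C(=O)Oc1cc(OCOC)cc(OCOC)c1
F7 | step 2 | 2-iodo-3,5-bis(methoxymethoxy)phenyl diethylcarbamate | CCN(CC)C(=O)Oc1cc(OCOC)cc(OCOC)c1I
A1 | alternative 1 | (S)-7-O-triisopropylsilyl-3'-O-tert-butyldimethylsilyl monotesone A | CC(C)=CCOc1ccc([C@@H]2CC(=O)c3c(O)cc(O[Si](C(C)C)(C(C)C)C(C)C)cc3O2)cc1O[Si](C)(C)C(C)(C)C
A2 | alternative 1 | (S)-2-[3-(tert-butyldimethylsilyloxy)-4-(3-methylbut-2-enyloxy)phenyl]-6-(diazoacetyl)-2,3-dihydro-4H-pyran-4-one | CC(C)=CCOc1ccc([C@@H]2CC(=O)C=C(C(=O)C=[N+]=[N-])O2)cc1O[Si](C)(C)C(C)(C)C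
A3 | alternative 1 | (triisopropylsilyloxy)ethyne | C#CO[Si](C(C)C)(C(C)C)C(C)C
A4 | alternative 2 | (2S,4S)-2-[4-(benzyloxy)-3-(tert-butyldimethylsilyloxy)phenyl]-5,7-bis(tert-butyldimethylsilyloxy)-4-methoxychroman | c1ccccc1COc1ccc([C@@H]2C[C@H](OC)c3c(O[Si](C)(C)C(C)(C)C)cc(O[Si](C)(C)C(C)(C)C)cc3O2)cc1O[Si](C)(C)C(C)(C)C
A5 | alternative 2 | 2-hydroxy-4,6-bis(tert-butyldimethylsilyloxy)benzaldehyde | O=Cc1c(O)cc(O[Si](C)(C)C(C)(C)C)cc1O[Si](C)(C)C(C)(C)C
A6 | alternative 2 | 1-(benzyloxy)-2-(tert-butyldimethylsilyloxy)-4-vinylbenzene | C=Cc1ccc(OCc2ccccc2)c(O[Si](C)(C)C(C)(C)C)c1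
A7 | alternative 2 | trimethyl orthoformate | COC(OC)OC
A8 | alternative 3 | (S)-5,7,3'-tri-O-methoxymethyl monotesone A (identical with 16) | CC(C)=CCOc1ccc([C@@H]2CC(=O)c3c(OCOC)cc(OCOC)cc3O2)cc1OCOC
A9 | alternative 3 | 3,5-bis(methoxymethoxy)-2-(trimethylsilyl)phenyl trifluoromethanesulfonate | FC(F)(F)S(=O)(=O)Oc1cc(OCOC)cc(OCOC)c1[Si](C)(C)C
A10 | alternative 3 | methyl (S)-3-hydroxy-3-[3-(methoxymethoxy)-4-(3-methylbut-2-enyloxy)phenyl]propanoate | CC(C)=CCOc1ccc([C@@H](O)CC(=O)OC)cc1OCOC
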